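**Retrosynthetic overview**
1. Target ⇐ desilylation and diacetylation of macrocycle 26; the 11-membered ring is closed last at C7–C8 by Ni/Cr coupling of a C7 aldehyde with a C8 enol triflate.
2. The C2=C3 diene ⇐ E-selective Wittig reaction of an allylic tributylphosphonium ylide (from the isopropenyl group) with (R)-lactol 21, which carries C3–C7 and the C5 methyl stereocentre (from desymmetrised dimethyl 3-methylglutarate).
3. The C15/C16 trans-diol, C9–Me and C8–OTf ⇐ enone of cis-hydrindenone 8 (convex-face epoxidation, enolate methylation and triflation, opening of the allylic epoxide with water).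
4. 8 ⇐ key step: enantioselective desymmetrising intramolecular ene cyclisation of prochiral cyclohexadienone 7, which sets C10, C11 and C14 and creates the isopropenyl group (future C1=CH2 and C2).
5. 7 ⇐ p-cresol by oxidative dearomative para-allylation, anti-Markovnikov Wacker oxidation and Wittig reaction. Ring order: six-membered (from the arene) → five-membered (ene) → eleven-membered (Ni/Cr).

Assumption: labels C1–C16 follow the ring-atom order of the target SMILES (C1 bears the exocyclic CH2; C2=C3; C5–Me; C7–OAc; C8=C9 with C9–Me; C10 and C14 ring fusion; C15–OAc; C16–OH). Bicyclic intermediates use indene numbering (C5 = C8, C4 = C9, C3a = C10, C3 = C11, C7a = C14, C7 = C15, C6 = C16).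

**Route**

Step 1
Reactants: 1 p-cresol; 2 allyltrimethylsilane
Product: 3 4-allyl-4-methylcyclohexa-2,5-dien-1-one
Conditions: PhI(OAc)2 (1.1 equiv), 2 (4 equiv), (CF3)2CHOH/CH2Cl2, −15 °C
Reagents that add atoms: none
Why: Oxidative dearomatisation (λ3-iodane-mediated oxidative Hosomi–Sakurai allylation): the HFIP-stabilised phenoxenium ion is captured by the allylsilane at the methyl-bearing para carbon, which cannot rearomatise, giving an achiral 4,4-disubstituted dienone.

Step 2
Reactants: 3 4-allyl-4-methylcyclohexa-2,5-dien-1-one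
Product: 4 3-(1-methyl-4-oxocyclohexa-2,5-dien-1-yl)propanal
Conditions: PdCl2(PhCN)2 (10 mol %), CuCl2·2H2O (10 mol %), AgNO2 (5 mol %), O2 (1 atm), t-BuOH/MeNO2, 23 °C
Reagents that add atoms: dioxygen O=O
Why: Nitrite-modified aldehyde-selective (anti-Markovnikov) Wacker oxidation of the terminal alkene; the electron-poor dienone double bonds do not react with Pd(II).

Step 3
Reactants: 4 3-(1-methyl-4-oxocyclohexa-2,5-dien-1-yl)propanal; 5 isopropyltriphenylphosphonium iodide
Product: 7 4-methyl-4-(4-methylpent-3-en-1-yl)cyclohexa-2,5-dien-1-one, via isopropylidenetriphenylphosphorane 6 (not isolated)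
Conditions: 5, n-BuLi, THF, 0 °C; then 4, −78 → 0 °C
Reagents that add atoms: none
Why: Wittig olefination; the non-stabilised ylide reacts with the aldehyde much faster than with the cross-conjugated (vinylogously deactivated) dienone carbonyl, and no stereocentre or alkene geometry is at stake.

Step 4 (key step)
Reactants: 7 4-methyl-4-(4-methylpent-3-en-1-yl)cyclohexa-2,5-dien-1-one
Product: 8 (3R,3aR,7aR)-7a-methyl-3-(prop-1-en-2-yl)-1,2,3,3a,4,7a-hexahydro-5H-inden-5-one
Conditions: cationic o-tolyl-oxazaborolidine·HNTf2 (20 mol %, using the enantiomer that gives (3R,3aR,7aR)-8), CH2Cl2, −78 → −20 °C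
Reagents that add atoms: none
Why: Proposed new method: chiral-Lewis-acid-catalysed desymmetrising intramolecular type I conjugate-ene cyclisation; the boron cation binds the dienone carbonyl and differentiates the two enantiotopic enone arms, the trisubstituted alkene attacks the β-carbon (C10) of one arm through its less substituted terminus (C11, five-membered ring) while an allylic methyl hydrogen is passed suprafacially to the α-carbon (C9) in a concerted asynchronous transition state, which forces cis ring fusion (C10/C14) and places the new isopropenyl group cis to C9 at C11, and the non-basic triflimide counter-ion gives the alternative exo ion pair no product-forming exit; closest known reaction types are thermal and Lewis-acid-promoted type I ene cyclisations of 1,6-dienes onto enone or enoate enophiles (cis-selective) and chiral-acid-catalysed desymmetrisations of 4,4-disubstituted cyclohexadienones.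

Step 5
Reactants: 8 (3R,3aR,7aR)-7a-methyl-3-(prop-1-en-2-yl)-1,2,3,3a,4,7a-hexahydro-5H-inden-5-one
Product: 9 6,7-epoxide of 8 (oxirane O cis to the 7a-methyl)
Conditions: 30% H2O2, NaOH (cat.), MeOH, 0 °C
Reagents that add atoms: hydrogen peroxide OO
Why: Weitz–Scheffer nucleophilic epoxidation, selective for the enone over the isopropenyl group; hydroperoxide adds to C15 from the convex face of the cis-hydrindenone (the side of the angular methyl, away from the cyclopentane ring and the endo isopropenyl group), so the oxirane is cis to C14–Me.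

Step 6
Reactants: 9 6,7-epoxide of 8
Product: 11 4-methyl derivative of 9 (C4 epimer mixture), via lithium enolate 10 (not isolated)
Conditions: LDA, THF, −78 °C; then MeI, DMPU, −78 → −40 °C
Reagents that add atoms: iodomethane CI
Why: Kinetic enolate alkylation; C9 is the only enolisable α-carbon because C16 is an oxirane carbon, and the C9 configuration is irrelevant since it becomes sp2 in step 7.

Step 7
Reactants: 11 4-methyl derivative of 9
Product: 13 6,7-epoxy-4,7a-dimethyl-3-(prop-1-en-2-yl)-2,3,3a,6,7,7a-hexahydro-1H-inden-5-yl triflate, via potassium enolate 12 (not isolated)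
Conditions: KHMDS, THF, −78 °C; then PhNTf2, −78 → 0 °C
Reagents that add atoms: N-phenyl-bis(trifluoromethanesulfonimide) O=S(=O)(N(c1ccccc1)S(=O)(=O)C(F)(F)F)C(F)(F)F
Why: Regiodefined enol triflate formation; deprotonation is only possible at C9–H, giving the tetrasubstituted C8=C9 enolate that is O-sulfonylated.

Step 8
Reactants: 13 epoxy enol triflate
Product: 14 3-(3-chloroprop-1-en-2-yl) analogue of 13
Conditions: Ca(OCl)2, CO2 (dry ice), CH2Cl2/H2O, 0 °C
Reagents that add atoms: calcium hypochlorite [Ca+2].[O-]Cl.[O-]Cl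
Why: Ene-type allylic chlorination by HOCl; the 1,1-disubstituted isopropenyl alkene is the only electron-rich olefin (the enol triflate is deactivated) and gives the transposed 2-substituted allyl chloride.

Step 9
Reactants: 14 allylic chloride epoxide
Product: 15 trans-6,7-diol triflate (6-OH trans to 7-OH; 7-OH cis to 7a-Me)
Conditions: HClO4 (5 mol %), THF/H2O 3:1, 0 → 23 °C
Reagents that add atoms: water O
Why: Acid-catalysed epoxide hydrolysis; water attacks the allylic, non-neopentyl C16 with inversion (SN2-like trans opening), so C16–OH ends on the cyclopentane face and C15–OH stays cis to C14–Me.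

Step 10
Reactants: 15 trans-6,7-diol triflate
Product: 16 6-O-TBS ether of 15
Conditions: TBSOTf (1.05 equiv), 2,6-lutidine, CH2Cl2, −78 °C
Reagents that add atoms: tert-butyldimethylsilyl trifluoromethanesulfonate CC(C)(C)[Si](C)(C)OS(=O)(=O)C(F)(F)F
Why: Site-selective silylation; the allylic C16–OH reacts much faster than the neopentyl C15–OH next to the quaternary centre.

Step 11
Reactants: 17 dimethyl 3-methylglutarate
Product: 18 (R)-5-methoxy-3-methyl-5-oxopentanoic acid
Conditions: pig liver esterase, pH 7 phosphate buffer/MeOH 4:1, −10 °C (pH-stat)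
Reagents that add atoms: water O
Why: Enzymatic desymmetrisation of a prochiral diester (hydrolysis of the pro-S ester group) sets the future C5 methyl stereocentre.

Step 12
Reactants: 18 (R)-5-methoxy-3-methyl-5-oxopentanoic acid
Product: 20 (R)-4-methyltetrahydro-2H-pyran-2-one, via hydroxy ester 19 (not isolated)
Conditions: BH3·SMe2, THF, 0 → 23 °C; MeOH quench; then p-TsOH (cat.), benzene, 60 °C
Reagents that add atoms: none
Why: Chemoselective borane reduction of the carboxylic acid in the presence of the ester, then acid-catalysed lactonisation; the stereocentre is untouched.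

Step 13
Reactants: 20 (R)-4-methyltetrahydro-2H-pyran-2-one
Product: 21 (4R)-4-methyltetrahydro-2H-pyran-2-ol
Conditions: DIBAL-H (1.1 equiv), CH2Cl2, −78 °C; Rochelle salt
Reagents that add atoms: none
Why: Partial reduction of the lactone; the tetrahedral aluminium hemiacetal is stable at −78 °C and gives the lactol on work-up.

Step 14
Reactants: 16 6-O-TBS allylic chloride triflate; 21 (4R)-4-methyltetrahydro-2H-pyran-2-ol
Product: 24 (2E)-diene primary alcohol (C7/C8 seco compound), via phosphonium chloride 22 (not isolated), via phosphonium ylide 23 (not isolated)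
Conditions: PBu3, MeCN, 50 °C; evaporate; LiHMDS (1.05 equiv), THF, −78 °C; then 21 (1.5 equiv), −78 → 23 °C
Reagents that add atoms: none
Why: SN2 quaternisation followed by Wittig olefination of the semi-stabilised allylic tributylphosphonium ylide with the open hydroxy-aldehyde form of the lactol; such ylides are E-selective, giving the C2=C3 (E)-alkene next to the C1 exo-methylene and freeing the C7 primary alcohol.

Step 15
Reactants: 24 (2E)-diene primary alcohol
Product: 25 C7 aldehyde
Conditions: TEMPO (10 mol %), PhI(OAc)2 (1.2 equiv), CH2Cl2, 23 °C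
Reagents that add atoms: none
Why: Oxoammonium (TEMPO) oxidation, selective for the primary alcohol over the hindered secondary C15–OH.

Step 16
Reactants: 25 C7 aldehyde
Product: 26 macrocyclic (7S)-7,15-diol 16-O-TBS ether
Conditions: CrCl2 (8 equiv), NiCl2 (0.2 equiv), chiral sulfonamide ligand (the antipode that furnishes the 7S alcohol), Et3N, THF/DMF, 2 mM (syringe pump), 23 °C
Reagents that add atoms: none
Why: Nozaki–Hiyama–Kishi macrocyclisation (Ni inserts into C8–OTf, transmetalation to Cr(III), alkenylchromium adds to the aldehyde) closes the 11-membered ring; the C7 carbinol is set by the chiral sulfonamide ligand on chromium (reagent control).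

Step 17
Reactants: 26 macrocyclic 7,15-diol 16-O-TBS ether
Product: 27 7,15-di-O-acetate 16-O-TBS ether
Conditions: Ac2O, DMAP, Et3N, CH2Cl2, 23 → 40 °C
Reagents that add atoms: acetic anhydride CC(=O)OC(C)=O
Why: DMAP-catalysed acylation of both free hydroxyls (allylic C7–OH and neopentyl C15–OH) while C16–O stays silylated.

Step 18
Reactants: 27 7,15-di-O-acetate 16-O-TBS ether
Product: 28 CNP0323842.1 (target)
Conditions: HF·pyridine, pyridine/THF, 0 → 23 °C
Reagents that add atoms: none
Why: Fluoride-mediated Si–O cleavage under buffered acidic conditions frees C16–OH without acetyl migration.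

**Compound list**
1 | p-cresol | Cc1ccc(O)cc1 | starting material
2 | allyltrimethylsilane | C=CC[Si](C)(C)C | starting material
3 | 4-allyl-4-methylcyclohexa-2,5-dien-1-one | C=CCC1(C)C=CC(=O)C=C1 | intermediate
4 | 3-(1-methyl-4-oxocyclohexa-2,5-dien-1-yl)propanal | O=CCCC1(C)C=CC(=O)C=C1 | intermediate
5 | isopropyltriphenylphosphonium iodide | CC(C)[P+](c1ccccc1)(c1ccccc1)c1ccccc1.[I-] | starting material
6 | isopropylidenetriphenylphosphorane (not isolated) | CC(C)=P(c1ccccc1)(c1ccccc1)c1ccccc1 | intermediate
7 | 4-methyl-4-(4-methylpent-3-en-1-yl)cyclohexa-2,5-dien-1-one (prochiral) | CC(C)=CCCC1(C)C=CC(=O)C=C1 | intermediate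
8 | (3R,3aR,7aR)-7a-methyl-3-(prop-1-en-2-yl)-1,2,3,3a,4,7a-hexahydro-5H-inden-5-one (cis-fused; isopropenyl cis to C4) | O=C1C[C@@H]2[C@H](C(C)=C)CC[C@]2(C)C=C1 | intermediate
9 | 6,7-epoxide of 8, oxirane O cis to the 7a-methyl | O=C1C[C@@H]2[C@H](C(C)=C)CC[C@]2(C)[C@H]3O[C@@H]13 | intermediate
10 | lithium C4=C5 enolate of 9 (not isolated) | [Li+].[O-]C1=C[C@@H]2[C@H](C(C)=C)CC[C@]2(C)[C@H]3O[C@@H]13 | intermediate
11 | 4-methyl derivative of 9 (C4 epimers) | O=C1C(C)[C@@H]2[C@H](C(C)=C)CC[C@]2(C)[C@H]3O[C@@H]13 | intermediate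
12 | potassium C4=C5 enolate of 11 (not isolated) | [K+].[O-]C1=C(C)[C@@H]2[C@H](C(C)=C)CC[C@]2(C)[C@H]3O[C@@H]13 | intermediate
13 | 6,7-epoxy-4,7a-dimethyl-3-(prop-1-en-2-yl)-2,3,3a,6,7,7a-hexahydro-1H-inden-5-yl triflate | O=S(=O)(OC1=C(C)[C@@H]2[C@H](C(C)=C)CC[C@]2(C)[C@H]3O[C@@H]13)C(F)(F)F | intermediate
14 | 3-(3-chloroprop-1-en-2-yl) analogue of 13 | O=S(=O)(OC1=C(C)[C@@H]2[C@H](C(CCl)=C)CC[C@]2(C)[C@H]3O[C@@H]13)C(F)(F)F | intermediate
15 | trans-6,7-diol enol triflate (6-OH on the cyclopentane face, 7-OH cis to 7a-Me) | O=S(=O)(OC1=C(C)[C@@H]2[C@H](C(CCl)=C)CC[C@]2(C)[C@@H](O)[C@@H]1O)C(F)(F)F | intermediate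
16 | 6-O-TBS ether of 15 | O=S(=O)(OC1=C(C)[C@@H]2[C@H](C(CCl)=C)CC[C@]2(C)[C@@H](O)[C@@H]1O[Si](C)(C)C(C)(C)C)C(F)(F)F | intermediate
17 | dimethyl 3-methylglutarate | COC(=O)CC(C)CC(=O)OC | starting material
18 | (R)-5-methoxy-3-methyl-5-oxopentanoic acid | COC(=O)C[C@H](C)CC(=O)O | intermediate
19 | methyl (R)-5-hydroxy-3-methylpentanoate (not isolated) | COC(=O)C[C@H](C)CCO | intermediate
20 | (R)-4-methyltetrahydro-2H-pyran-2-one | O=C1C[C@H](C)CCO1 | intermediate
21 | (4R)-4-methyltetrahydro-2H-pyran-2-ol (anomers) | OC1C[C@H](C)CCO1 | intermediate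
22 | allylic tributylphosphonium chloride from 16 (not isolated) | O=S(=O)(OC1=C(C)[C@@H]2[C@H](C(C[P+](CCCC)(CCCC)CCCC)=C)CC[C@]2(C)[C@@H](O)[C@@H]1O[Si](C)(C)C(C)(C)C)C(F)(F)F.[Cl-] | intermediate
23 | allylic tributylphosphonium ylide (not isolated) | O=S(=O)(OC1=C(C)[C@@H]2[C@H](C(C=P(CCCC)(CCCC)CCCC)=C)CC[C@]2(C)[C@@H](O)[C@@H]1O[Si](C)(C)C(C)(C)C)C(F)(F)F | intermediate
24 | (2E)-diene with C7 primary alcohol, C8 enol triflate, C15–OH, C16–OTBS | O=S(=O)(OC1=C(C)[C@@H]2[C@H](C(=C)/C=C/C[C@H](C)CCO)CC[C@]2(C)[C@@H](O)[C@@H]1O[Si](C)(C)C(C)(C)C)C(F)(F)F | intermediate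
25 | C7 aldehyde of 24 | O=S(=O)(OC1=C(C)[C@@H]2[C@H](C(=C)/C=C/C[C@H](C)CC=O)CC[C@]2(C)[C@@H](O)[C@@H]1O[Si](C)(C)C(C)(C)C)C(F)(F)F | intermediate
26 | macrocyclic (7S)-7,15-diol 16-O-TBS ether | C=C1/C=C/C[C@H](C)C[C@H](O)C2=C(C)[C@@H]3[C@H]1CC[C@]3(C)[C@@H](O)[C@@H]2O[Si](C)(C)C(C)(C)C | intermediate
27 | 7,15-di-O-acetate 16-O-TBS ether | C=C1/C=C/C[C@H](C)C[C@H](OC(C)=O)C2=C(C)[C@@H]3[C@H]1CC[C@]3(C)[C@@H](OC(C)=O)[C@@H]2O[Si](C)(C)C(C)(C)C | intermediate
28 | CNP0323842.1 (5S,7S,10S,11R,14S,15R,16R in the labels above) | C=C1/C=C/C[C@H](C)C[C@H](OC(C)=O)C2=C(C)[C@@H]3[C@H]1CC[C@]3(C)[C@@H](OC(C)=O)[C@@H]2O | target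

**Step count and risks**
Total steps: 18 (15 on the core line, 3 for the lactol fragment). Longest linear sequence: 15 (steps 1–10 and 14–18).

Most likely to fail:

Step 1 (oxidative para-allylation of unblocked p-cresol). Ortho attack and formal [3+2] benzofuran formation may compete. The fallback sets out from 1 and returns at 3. Both ortho positions are brominated (Br2, AcOH) to give 2,6-dibromo-4-methylphenol F1. The same λ3-iodane/allylsilane dearomatisation on this para-only substrate gives 4-allyl-2,6-dibromo-4-methylcyclohexa-2,5-dien-1-one F2. The two vinylic bromides are then removed by Pd-catalysed hydrodebromination (Pd(PPh3)4, Bu3SnH, toluene) to give 3.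

Step 4 (catalytic asymmetric ene). A stepwise cationic pathway could give the C11 epimer, an isopropylidene isomer, a cyclobutane or low ee. The sense of induction must be assigned experimentally. The fallback sets out from 7 and returns at 8, separating symmetry breaking from ring formation. Copper hydride conjugate reduction (Cu(OAc)2, DTBM-SEGPHOS of the appropriate hand, PMHS) desymmetrises 7 to (R)-4-methyl-4-(4-methylpent-3-en-1-yl)cyclohex-2-en-1-one F3. A purely thermal, concerted type I ene reaction on the single remaining enone arm (toluene, sealed tube, about 180 °C) gives (3R,3aR,7aR)-7a-methyl-3-(prop-1-en-2-yl)octahydro-5H-inden-5-one F4, with the cis relationships fixed by the pericyclic geometry. Kinetic enolisation away from the ring fusion (LiTMP, TMSCl, −78 °C) gives the C5=C6 trimethylsilyl enol ether F5, and Saegusa oxidation (Pd(OAc)2, MeCN) restores the enone 8.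

Step 16 (11-membered Ni/Cr closure at a tetrasubstituted, flanked triflate; C7 configuration). The fallback forms C7–C8 intermolecularly and closes the ring at the unhindered C2=C3 bond. It sets out from 16 and from hydroxy ester 19 and returns at 26. Arbuzov reaction of 16 (P(OEt)3, NaI, 90 °C) gives the diethyl allylic phosphonate F6. Dess–Martin oxidation of 19 (borane reduction stopped before lactonisation) gives methyl (R)-3-methyl-5-oxopentanoate F7. Ligand-controlled intermolecular Ni/Cr coupling of F6 with F7 gives, after spontaneous lactonisation of the C7 alkoxide onto the C3 ester, the δ-lactone F8. DIBAL-H at −78 °C gives the lactol F9. Intramolecular Horner–Wadsworth–Emmons olefination of its open aldehyde form (KHMDS, 18-crown-6, THF, high dilution) forms the (2E)-diene and gives 26.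

**Further compounds**
F1 | step 1 | 2,6-dibromo-4-methylphenol | Cc1cc(Br)c(O)c(Br)c1
F2 | step 1 | 4-allyl-2,6-dibromo-4-methylcyclohexa-2,5-dien-1-one | C=CCC1(C)C=C(Br)C(=O)C(Br)=C1
F3 | step 4 | (R)-4-methyl-4-(4-methylpent-3-en-1-yl)cyclohex-2-en-1-one | O=C1C=C[C@](C)(CCC=C(C)C)CC1
F4 | step 4 | (3R,3aR,7aR)-7a-methyl-3-(prop-1-en-2-yl)octahydro-5H-inden-5-one | O=C1C[C@@H]2[C@H](C(C)=C)CC[C@]2(C)CC1
F5 | step 4 | C5=C6 trimethylsilyl enol ether of F4 | C[Si](C)(C)OC=1C[C@@H]2[C@H](C(C)=C)CC[C@]2(C)CC=1
F6 | step 16 | diethyl allylic phosphonate from 16 (Cl replaced by P(O)(OEt)2) | O=S(=O)(OC1=C(C)[C@@H]2[C@H](C(CP(=O)(OCC)OCC)=C)CC[C@]2(C)[C@@H](O)[C@@H]1O[Si](C)(C)C(C)(C)C)C(F)(F)F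
F7 | step 16 | methyl (R)-3-methyl-5-oxopentanoate | COC(=O)C[C@H](C)CC=O
F8 | step 16 | δ-lactone from C7–C8 coupling of F6 with F7 (C7–O acylated by C3) | O=C1C[C@H](C)C[C@H](O1)C2=C(C)[C@@H]3[C@H](C(CP(=O)(OCC)OCC)=C)CC[C@]3(C)[C@@H](O)[C@@H]2O[Si](C)(C)C(C)(C)C
F9 | step 16 | lactol from F8 | OC1C[C@H](C)C[C@H](O1)C2=C(C)[C@@H]3[C@H](C(CP(=O)(OCC)OCC)=C)CC[C@]3(C)[C@@H](O)[C@@H]2O[Si](C)(C)C(C)(C)C
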